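A direct plan would form the C7–C8 bond (C7 carbinol carbon, C8 ether carbon, C9 methyl carbon) by an auxiliary-controlled syn glycolate aldol of the N-(aryloxyacetyl)oxazolidinone A1 with 3,4-dimethoxybenzaldehyde, would cleave the auxiliary reductively to the 1,3-diol A2, would reduce C9 to a methyl group through its tosylate, and would invert C7 through the ketone A3. Its weakest steps would be the aldol addition, because an enolate with the bulky 2,6-dimethoxyphenoxy group and an electron-rich aldehyde would add slowly and reversibly; the removal of the C9 oxygen, three steps that would add length but no complexity; and the oxidation–reduction pair, which would only repair C7 and would pass through a ketone that can epimerise at C8.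

The new route disconnects the C7–C1 bond to ring A (the 3,4-dimethoxyphenyl ring) instead of C7–C8. C8, its methyl group C9 and the hindered ether to ring B (the 4-allyl-2,6-dimethoxyphenyl ring) are taken from lactic acid by one SN2 inversion beside an ester. In the key step a non-chelating aryltitanium reagent adds ring A to the (S)-α-aryloxy aldehyde; it exploits the C8–O bond to ring B, a strong σ-acceptor but a poor chelator, so that the polar Felkin–Anh mode should give the erythro (7R,8S) carbinol and the C7–C1 bond in one operation. No aldol, no deoxygenation of C9 and no correction of C7 remain.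

Key step: step 3

Step 1
Reactants: 1 4-allyl-2,6-dimethoxyphenol; 2 methyl (R)-lactate
Product: 4 methyl (S)-2-(4-allyl-2,6-dimethoxyphenoxy)propanoate, via alkoxyphosphonium aryloxide ion pair 3 (not isolated)
Conditions: PPh3, DIAD, THF, 0 °C → rt
Reagents that add atoms: none
Why: Mitsunobu etherification (SN2 with inversion): the oxyphosphonium group on C2 of the lactate, activated by the neighbouring ester, is displaced by the phenoxide of 1 (pKa about 10), so that the (R)-alcohol gives the (S)-aryl ether that becomes C8, and displacement at a carbon α to a carbonyl group tolerates the two ortho methoxy groups.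

Step 2
Reactants: 4 methyl (S)-2-(4-allyl-2,6-dimethoxyphenoxy)propanoate
Product: 6 (S)-2-(4-allyl-2,6-dimethoxyphenoxy)propanal, via aluminium hemiacetal 5 (not isolated)
Conditions: iBu2AlH (1.05 equiv), CH2Cl2, −78 °C; MeOH, then aq. potassium sodium tartrate; crude 6 used directly
Reagents that add atoms: none
Why: Partial ester reduction with a dialkylaluminium hydride: at −78 °C the tetrahedral aluminium hemiacetal 5, stabilised by the neighbouring aryloxy oxygen, should not collapse before the quench, so that the aldehyde is released only on work-up; C8 is not involved and the allyl group is not hydroaluminated at this temperature.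

Step 3
Reactants: 6 (S)-2-(4-allyl-2,6-dimethoxyphenoxy)propanal; 7 4-bromo-1,2-dimethoxybenzene
Product: 11 (1R,2S)-2-(4-allyl-2,6-dimethoxyphenoxy)-1-(3,4-dimethoxyphenyl)propan-1-ol, via aryllithium 8 (not isolated), via aryltitanium triisopropoxide 9 (not isolated), via titanium alkoxide 10 (not isolated)
Conditions: 7, n-BuLi, THF, −78 °C; ClTi(OiPr)3, −78 → −40 °C; then 6, −78 → 0 °C; aq. NH4Cl
Reagents that add atoms: none
Why: Bromine–lithium exchange on 7 and transmetalation with ClTi(OiPr)3 give the aryltitanium 9, which transfers its aryl group to the formyl carbon of 6 through a compact four-centre transition state, a non-chelation-controlled organotitanium carbonyl addition of the kind well known for α-alkoxy aldehydes. No ring is closed; the one new stereocentre, C7, is set by 1,2-induction from C8 according to the polar Felkin–Anh model: the C8–O bond to ring B stands anti to the incoming aryl group, the aryl group passes the C8 hydrogen, and attack on the Re face of the formyl group gives the (7R) carbinol, that is the erythro (1R,2S) isomer. The selectivity that is needed is non-chelation over chelation control (a chelate would lead to the threo epimer), and it should be secured by the weak Lewis acidity and the crowded, alkoxide-saturated coordination sphere of the Ti(OiPr)3 group and by the low basicity of the di-ortho-substituted aryl ether oxygen. The reagent is only weakly basic, so C8 of the aldehyde should not epimerise, the allyl group and the methyl ethers are inert, and any threo epimer should be removable by chromatography.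

Compound list

1 | 4-allyl-2,6-dimethoxyphenol | C=CCc1cc(OC)c(O)c(OC)c1 | starting material
2 | methyl (R)-lactate, methyl (2R)-2-hydroxypropanoate | C[C@@H](O)C(=O)OC | starting material
3 | [(2R)-1-methoxy-1-oxopropan-2-yl]oxy(triphenyl)phosphonium 4-allyl-2,6-dimethoxyphenoxide (not isolated) | C[C@@H](O[P+](c1ccccc1)(c1ccccc1)c1ccccc1)C(=O)OC.[O-]c1c(OC)cc(CC=C)cc1OC | intermediate
4 | methyl (S)-2-(4-allyl-2,6-dimethoxyphenoxy)propanoate | C=CCc1cc(OC)c(O[C@@H](C)C(=O)OC)c(OC)c1 | intermediate
5 | diisobutylaluminium hemiacetal of 4 (not isolated) | C=CCc1cc(OC)c(O[C@@H](C)C(OC)O[Al](CC(C)C)CC(C)C)c(OC)c1 | intermediate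
6 | (S)-2-(4-allyl-2,6-dimethoxyphenoxy)propanal | C=CCc1cc(OC)c(O[C@@H](C)C=O)c(OC)c1 | intermediate
7 | 4-bromo-1,2-dimethoxybenzene | COc1ccc(Br)cc1OC | starting material
8 | (3,4-dimethoxyphenyl)lithium (not isolated) | [Li]c1ccc(OC)c(OC)c1 | intermediate
9 | (3,4-dimethoxyphenyl)titanium triisopropoxide (not isolated) | CC(C)O[Ti](OC(C)C)(OC(C)C)c1ccc(OC)c(OC)c1 | intermediate
10 | triisopropoxytitanium alkoxide of 11 (not isolated) | C=CCc1cc(OC)c(O[C@@H](C)[C@H](O[Ti](OC(C)C)(OC(C)C)OC(C)C)c2ccc(OC)c(OC)c2)c(OC)c1 | intermediate
11 | (1R,2S)-2-(4-allyl-2,6-dimethoxyphenoxy)-1-(3,4-dimethoxyphenyl)propan-1-ol | C=CCc1cc(OC)c(O[C@@H](C)[C@H](O)c2ccc(OC)c(OC)c2)c(OC)c1 | target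

Total step count: 3. Longest linear sequence: 3.

Steps most likely to fail

1. Step 3 (facial selectivity of the aryl transfer). A chelated transition state through the ether oxygen on C8, or enolisation of 6 before the addition, would erode the erythro selectivity. The fallback sets out from 6 and comes back at 11, and it would change the control element from the substrate to a chiral catalyst. 3,4-Dimethoxyphenylboronic acid F3 and Et2Zn in toluene would give ethyl(3,4-dimethoxyphenyl)zinc F4. This reagent would transfer its aryl group to 6 at about −10 °C under ligand acceleration by a chiral β-amino alcohol (3-exo-morpholinoisoborneol), taken in the enantiomeric form that directs the aryl group to the Re face of the formyl group. Ligand control and the Felkin–Anh preference of 6 would then act in the same sense and give 11 directly.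

2. Step 2 (control of the reduction level and of C8). Over-reduction to the primary alcohol, or enolisation of the α-aryloxy aldehyde during work-up, would lower the yield or the optical purity. The fallback sets out from 4 and comes back at 6. Full reduction with LiBH4 in THF would give (S)-2-(4-allyl-2,6-dimethoxyphenoxy)propan-1-ol F2. A non-basic oxidation with Dess–Martin periodinane in NaHCO3-buffered CH2Cl2 would then give 6, to be used without purification.

3. Step 1 (slow displacement at the oxyphosphonium stage). The di-ortho-substituted phenoxide may attack slowly, so that elimination or N-alkylation of the reduced azodicarboxylate would compete. The fallback sets out from 2 and comes back at 4. Tf2O and 2,6-lutidine (CH2Cl2, −78 °C) would convert 2 into methyl (R)-2-(trifluoromethylsulfonyloxy)propanoate F1. The potassium phenoxide of 1 (K2CO3, MeCN, −20 → 0 °C) would then displace the triflate with inversion to give 4.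

Further compounds

F1 | step 1 | methyl (R)-2-(trifluoromethylsulfonyloxy)propanoate | C[C@@H](OS(=O)(=O)C(F)(F)F)C(=O)OC
F2 | step 2 | (S)-2-(4-allyl-2,6-dimethoxyphenoxy)propan-1-ol | C=CCc1cc(OC)c(O[C@@H](C)CO)c(OC)c1
F3 | step 3 | 3,4-dimethoxyphenylboronic acid | OB(O)c1ccc(OC)c(OC)c1
F4 | step 3 | ethyl(3,4-dimethoxyphenyl)zinc | CC[Zn]c1ccc(OC)c(OC)c1
A1 | direct plan | (R)-4-benzyl-3-[2-(4-allyl-2,6-dimethoxyphenoxy)acetyl]oxazolidin-2-one | C=CCc1cc(OC)c(OCC(=O)N2[C@H](Cc3ccccc3)COC2=O)c(OC)c1
A2 | direct plan | (1S,2S)-2-(4-allyl-2,6-dimethoxyphenoxy)-1-(3,4-dimethoxyphenyl)propane-1,3-diol | C=CCc1cc(OC)c(O[C@H]([C@@H](O)c2ccc(OC)c(OC)c2)CO)c(OC)c1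
A3 | direct plan | (S)-2-(4-allyl-2,6-dimethoxyphenoxy)-1-(3,4-dimethoxyphenyl)propan-1-one | C=CCc1cc(OC)c(O[C@@H](C)C(=O)c2ccc(OC)c(OC)c2)c(OC)c1
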